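The depside ester is not made by acylation. In ring A the aroyloxy oxygen on C4 sits beside the C3 methyl carbon; if that carbon is read as a former formyl group, O4–C(=O) and C3–CHO are the two halves of the C2=C3 bond of a 2-arylbenzofuran. One ozonolysis therefore opens the furan, creates the hindered ester carbonyl on furan C2 (bearing ring B) and a formyl group on C3, and closes no ring. The precursor is a 4-hydroxy-6-methylbenzofuran-5-carboxylate carrying the tribenzylated, methyl-substituted ring B at C2, assembled from symmetric 2-iodoorcinol and an aryl alkyne; a final hydrogenation removes the benzyl groups and turns the formyl group into the C3 methyl.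

Key step: step 9

Remark: the target is achiral and 5-methylpyrogallol is assumed to be purchasable. The C4 phenol of the benzofuran is left unprotected on purpose: its hydrogen bond to the neighbouring ester deactivates it toward ozone, and a free ortho-hydroxyl assists the final deoxygenation of the formyl group. Ring A is the benzoate ring with the methyl ester; ring B is the trihydroxytoluoyl ring.

Step 1
Reactants: 1 5-methylpyrogallol; 2 benzyl bromide
Product: 3 1,2,3-tris(benzyloxy)-5-methylbenzene
Conditions: BnBr (excess), K2CO3, DMF, N2, 60 °C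
Reagents that add atoms: benzyl bromide, BrCc1ccccc1
Why: Williamson ether synthesis, in which the three phenoxides are alkylated by the benzylic bromide under carbonate base with exclusion of air to protect the electron-rich triol.

Step 2
Reactants: 3 1,2,3-tris(benzyloxy)-5-methylbenzene
Product: 5 2,3,4-tris(benzyloxy)-6-methylbenzaldehyde, via aryl iminium chloride 4 (not isolated)
Conditions: POCl3, DMF, 0 to 70 °C; then aq NaOAc
Reagents that add atoms: N,N-dimethylformamide, CN(C)C=O; water, O
Why: Vilsmeier–Haack formylation, in which the two open ring positions of 3 are equivalent by symmetry and activated by ortho and para benzyloxy groups, so the chloroiminium ion can enter only at the carbon that later becomes the ipso carbon of the depside acyl group.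

Step 3
Reactants: 5 2,3,4-tris(benzyloxy)-6-methylbenzaldehyde; 6 dimethyl (1-diazo-2-oxopropyl)phosphonate
Product: 7 1,2,3-tris(benzyloxy)-4-ethynyl-5-methylbenzene
Conditions: K2CO3, MeOH/THF, 0 °C to rt
Reagents that add atoms: dimethyl (1-diazo-2-oxopropyl)phosphonate, COP(=O)(OC)C(=[N+]=[N-])C(C)=O
Why: Seyferth–Gilbert homologation in the Ohira–Bestmann variant, in which methanolysis of the acetyl group releases the diazomethylphosphonate anion that olefinates the non-enolizable aldehyde and, after loss of N2 and 1,2-shift, gives the terminal alkyne under conditions harmless to benzyl ethers.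

Step 4
Reactants: 8 orcinol
Product: 9 2-iodo-5-methylbenzene-1,3-diol
Conditions: I2, NaHCO3, H2O/THF, 0 °C
Reagents that add atoms: iodine, II
Why: Electrophilic aromatic iodination of the phenolate under bicarbonate in water, which for resorcinols is directed to the carbon flanked by both hydroxyls and here keeps the mirror symmetry that makes the later furan closure unambiguous.

Step 5
Reactants: 9 2-iodo-5-methylbenzene-1,3-diol; 7 1,2,3-tris(benzyloxy)-4-ethynyl-5-methylbenzene
Product: 11 6-methyl-2-[2,3,4-tris(benzyloxy)-6-methylphenyl]-1-benzofuran-4-ol, via alkynylresorcinol 10 (not isolated)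
Conditions: PdCl2(PPh3)2 (cat.), CuI (cat.), Et3N, DMF, degassed, 70 °C
Reagents that add atoms: none
Why: Sonogashira coupling followed in the same pot by metal-assisted 5-endo-dig hydroalkoxylation of the o-alkynylphenol, where either hydroxyl of the symmetric resorcinol gives the same benzofuran and the other one remains as the C4 phenol.

Step 6
Reactants: 11 6-methyl-2-[2,3,4-tris(benzyloxy)-6-methylphenyl]-1-benzofuran-4-ol
Product: 13 4-hydroxy-6-methyl-2-[2,3,4-tris(benzyloxy)-6-methylphenyl]-1-benzofuran-5-carbaldehyde, via hydroxymethyl phenol 12 (not isolated)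
Conditions: MgCl2, Et3N, (CH2O)n, THF, reflux; then 1 M HCl
Reagents that add atoms: formaldehyde (as paraformaldehyde), C=O
Why: Casnati–Skattebøl ortho-formylation, in which the magnesium phenoxide delivers formaldehyde through a six-membered chelate to C5, the only free carbon ortho to the C4 hydroxyl, and a second formaldehyde oxidizes the benzylic alkoxide by hydride transfer, so furan C3 and C7 should stay untouched.

Step 7
Reactants: 13 4-hydroxy-6-methyl-2-[2,3,4-tris(benzyloxy)-6-methylphenyl]-1-benzofuran-5-carbaldehyde
Product: 14 4-hydroxy-6-methyl-2-[2,3,4-tris(benzyloxy)-6-methylphenyl]-1-benzofuran-5-carboxylic acid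
Conditions: NaClO2, NaH2PO4, 2-methyl-2-butene (large excess), t-BuOH/THF/H2O, 0 °C to rt
Reagents that add atoms: sodium chlorite, [Na+].[O-]Cl=O
Why: Lindgren–Pinnick oxidation, in which chlorous acid converts the chelated aldehyde into the salicylic acid while the excess alkene consumes the hypochlorous acid that could otherwise chlorinate the phenol ring or the furan double bond.

Step 8
Reactants: 14 4-hydroxy-6-methyl-2-[2,3,4-tris(benzyloxy)-6-methylphenyl]-1-benzofuran-5-carboxylic acid
Product: 15 methyl 4-hydroxy-6-methyl-2-[2,3,4-tris(benzyloxy)-6-methylphenyl]-1-benzofuran-5-carboxylate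
Conditions: MeI, KHCO3, DMF, rt
Reagents that add atoms: iodomethane, CI
Why: SN2 O-alkylation of the carboxylate, since bicarbonate ionizes only the carboxylic acid and the hydrogen-bonded C4 phenol is left free.

Step 9
Reactants: 15 methyl 4-hydroxy-6-methyl-2-[2,3,4-tris(benzyloxy)-6-methylphenyl]-1-benzofuran-5-carboxylate
Product: 18 methyl 3-formyl-2-hydroxy-6-methyl-4-{[2,3,4-tris(benzyloxy)-6-methylbenzoyl]oxy}benzoate, via primary ozonide 16 (not isolated), via methoxy hydroperoxide 17 (not isolated)
Conditions: O3/O2 (about one equivalent, Sudan Red 7B end-point), CH2Cl2/MeOH, −78 °C; then Me2S, −78 °C to rt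
Reagents that add atoms: ozone, [O-][O+]=O
Why: Criegee ozonolysis, in which ozone adds by 1,3-dipolar cycloaddition to the furan C2=C3 bond to give 16, whose cycloreversion leaves the ester C=O on the oxygen-bearing C2 and a carbonyl oxide on C3 that methanol captures as 17, which dimethyl sulfide reduces to a hemiacetal that loses methanol to the formyl group. The closest known reactions are the ozonolytic opening of 2-arylbenzofurans to 2-(aroyloxy)benzaldehydes and the cleavage of enol ethers to esters. No ring is closed (the furan is opened) and no stereocentre remains in 18, the two centres of racemic 16 being destroyed again. The step needs chemoselectivity for the furan double bond over two alkoxy arenes, three benzyl ethers and the phenol, and this should be secured because that bond is an aryl enol ether and by far the most nucleophilic π bond, the C4 phenol is deactivated by its hydrogen bond to the ester, and the dye end-point limits ozone to one equivalent. Once the bond is cleaved, ring A carries three acceptor groups and ring B an acyl group, so the product should be less prone to ozone than the substrate. The hindered aryl ester thus arises from a C–C bond made by cross-coupling and not from acylation of a phenol by a doubly ortho-substituted acid.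

Step 10
Reactants: 18 methyl 3-formyl-2-hydroxy-6-methyl-4-{[2,3,4-tris(benzyloxy)-6-methylbenzoyl]oxy}benzoate
Product: 21 methyl 2-hydroxy-3,6-dimethyl-4-[(2,3,4-trihydroxy-6-methylbenzoyl)oxy]benzoate, via debenzylated aldehyde 19 (not isolated), via benzylic alcohol 20 (not isolated)
Conditions: H2 (3 atm), 10% Pd/C, AcOH, 40 °C
Reagents that add atoms: none
Why: Catalytic hydrogenolysis, in which Pd/C cleaves the three O-benzyl bonds and, in acetic acid, reduces the formyl group next to the C2 hydroxyl through the benzylic alcohol to the methyl group, while the methyl ester and the depside ester, neither of them benzylic, should stay intact.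

Compound list
1 | 5-methylbenzene-1,2,3-triol (5-methylpyrogallol) | Cc1cc(O)c(O)c(O)c1 | starting material
2 | benzyl bromide | BrCc1ccccc1 | starting material
3 | 1,2,3-tris(benzyloxy)-5-methylbenzene | Cc1cc(OCc2ccccc2)c(OCc2ccccc2)c(OCc2ccccc2)c1 | intermediate
4 | N-methyl-N-{[2,3,4-tris(benzyloxy)-6-methylphenyl]methylidene}methanaminium chloride (aryl iminium chloride) | C[N+](C)=Cc1c(C)cc(OCc2ccccc2)c(OCc2ccccc2)c1OCc1ccccc1.[Cl-] | intermediate (not isolated)
5 | 2,3,4-tris(benzyloxy)-6-methylbenzaldehyde | O=Cc1c(C)cc(OCc2ccccc2)c(OCc2ccccc2)c1OCc1ccccc1 | intermediate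
6 | dimethyl (1-diazo-2-oxopropyl)phosphonate | COP(=O)(OC)C(=[N+]=[N-])C(C)=O | starting material
7 | 1,2,3-tris(benzyloxy)-4-ethynyl-5-methylbenzene | C#Cc1c(C)cc(OCc2ccccc2)c(OCc2ccccc2)c1OCc1ccccc1 | intermediate
8 | 5-methylbenzene-1,3-diol (orcinol) | Cc1cc(O)cc(O)c1 | starting material
9 | 2-iodo-5-methylbenzene-1,3-diol | Cc1cc(O)c(I)c(O)c1 | intermediate
10 | 5-methyl-2-{[2,3,4-tris(benzyloxy)-6-methylphenyl]ethynyl}benzene-1,3-diol | Cc1cc(O)c(C#Cc2c(C)cc(OCc3ccccc3)c(OCc3ccccc3)c2OCc2ccccc2)c(O)c1 | intermediate (not isolated)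
11 | 6-methyl-2-[2,3,4-tris(benzyloxy)-6-methylphenyl]-1-benzofuran-4-ol | Cc1cc(O)c2cc(-c3c(C)cc(OCc4ccccc4)c(OCc4ccccc4)c3OCc3ccccc3)oc2c1 | intermediate
12 | 5-(hydroxymethyl)-6-methyl-2-[2,3,4-tris(benzyloxy)-6-methylphenyl]-1-benzofuran-4-ol | OCc1c(C)cc2oc(-c3c(C)cc(OCc4ccccc4)c(OCc4ccccc4)c3OCc3ccccc3)cc2c1O | intermediate (not isolated)
13 | 4-hydroxy-6-methyl-2-[2,3,4-tris(benzyloxy)-6-methylphenyl]-1-benzofuran-5-carbaldehyde | O=Cc1c(C)cc2oc(-c3c(C)cc(OCc4ccccc4)c(OCc4ccccc4)c3OCc3ccccc3)cc2c1O | intermediate
14 | 4-hydroxy-6-methyl-2-[2,3,4-tris(benzyloxy)-6-methylphenyl]-1-benzofuran-5-carboxylic acid | OC(=O)c1c(C)cc2oc(-c3c(C)cc(OCc4ccccc4)c(OCc4ccccc4)c3OCc3ccccc3)cc2c1O | intermediate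
15 | methyl 4-hydroxy-6-methyl-2-[2,3,4-tris(benzyloxy)-6-methylphenyl]-1-benzofuran-5-carboxylate | COC(=O)c1c(C)cc2oc(-c3c(C)cc(OCc4ccccc4)c(OCc4ccccc4)c3OCc3ccccc3)cc2c1O | intermediate (key-step precursor)
16 | primary ozonide of 15: cis-fused 1,2,3-trioxolane spanning furan C2 and C3 (racemic, one enantiomer drawn) | COC(=O)c1c(C)cc2O[C@]3(c4c(C)cc(OCc5ccccc5)c(OCc5ccccc5)c4OCc4ccccc4)OOO[C@@H]3c2c1O | intermediate (not isolated)
17 | methyl 3-[hydroperoxy(methoxy)methyl]-2-hydroxy-6-methyl-4-{[2,3,4-tris(benzyloxy)-6-methylbenzoyl]oxy}benzoate (racemic at the acetal carbon) | COC(OO)c1c(O)c(C(=O)OC)c(C)cc1OC(=O)c1c(C)cc(OCc2ccccc2)c(OCc2ccccc2)c1OCc1ccccc1 | intermediate (not isolated)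
18 | methyl 3-formyl-2-hydroxy-6-methyl-4-{[2,3,4-tris(benzyloxy)-6-methylbenzoyl]oxy}benzoate | COC(=O)c1c(C)cc(OC(=O)c2c(C)cc(OCc3ccccc3)c(OCc3ccccc3)c2OCc2ccccc2)c(C=O)c1O | intermediate (key-step product)
19 | methyl 3-formyl-2-hydroxy-6-methyl-4-[(2,3,4-trihydroxy-6-methylbenzoyl)oxy]benzoate | COC(=O)c1c(C)cc(OC(=O)c2c(C)cc(O)c(O)c2O)c(C=O)c1O | intermediate (not isolated)
20 | methyl 2-hydroxy-3-(hydroxymethyl)-6-methyl-4-[(2,3,4-trihydroxy-6-methylbenzoyl)oxy]benzoate | COC(=O)c1c(C)cc(OC(=O)c2c(C)cc(O)c(O)c2O)c(CO)c1O | intermediate (not isolated)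
21 | methyl 2-hydroxy-3,6-dimethyl-4-[(2,3,4-trihydroxy-6-methylbenzoyl)oxy]benzoate | COC(=O)c1c(C)cc(OC(=O)c2c(C)cc(O)c(O)c2O)c(C)c1O | target

Total step count: 10. Longest linear sequence: 9 steps (steps 1, 2, 3, 5, 6, 7, 8, 9, 10, from 5-methylpyrogallol); the iodination of orcinol (step 4) is a one-step branch.

Steps most likely to fail

Step 9. Ozone may carry on past the furan bond into the benzyl ethers or the alkoxy arenes, or the primary ozonide may fragment in the reverse sense, so that methanol adds at C2 and ring A is expelled as a phenol. The fallback sets out from 15 and replaces ozone by singlet oxygen in an aprotic medium. Dye-sensitized photooxygenation (O2, tetraphenylporphyrin, visible light, CH2Cl2, −40 °C) should add across the furan C2=C3 bond in a [2+2] sense to give the cis-fused dioxetane F1. On warming to room temperature F1 should cleave its O–O and C2–C3 bonds to the ester and the formyl group. The route is rejoined at 18.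

Step 10. The deoxygenation may stall at the benzylic alcohol stage, where the aroyl group can shift to the new hydroxyl, and hydrogenolysis of the resulting benzylic ester would sever the depside. The fallback sets out from 18 and separates the two tasks. Kursanov–Parnes ionic hydrogenation (Et3SiH, CF3CO2H, CH2Cl2, 0 °C to rt) should reduce the hydroxyl-flanked aldehyde through its benzylic cation to methyl 2-hydroxy-3,6-dimethyl-4-{[2,3,4-tris(benzyloxy)-6-methylbenzoyl]oxy}benzoate F2, under acidic conditions where acyl shift is slow. Neutral hydrogenolysis (H2, Pd/C, EtOAc, rt) then removes the three benzyl groups. The route is rejoined at 21.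

Step 5. Oxidative homocoupling of the hindered alkyne, or a coupling that stops short of ring closure with the unprotected iodoresorcinol, would lower the throughput of the convergent step. The fallback sets out from 9 and separates coupling from cyclization. Acetylation (Ac2O, pyridine, rt) gives 2-iodo-5-methyl-1,3-phenylene diacetate F3. Sonogashira coupling of F3 with 7 (PdCl2(PPh3)2, CuI, Et3N, THF, 50 °C) gives 5-methyl-2-{[2,3,4-tris(benzyloxy)-6-methylphenyl]ethynyl}-1,3-phenylene diacetate F4. Cs2CO3 in MeOH/DMF at 60 °C should then remove both acetates to give 10 and close the furan by base-mediated 5-endo-dig attack of the phenoxide. The route is rejoined at 11.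

Further compounds
F1 | step 9 | cis-fused 1,2-dioxetane spanning furan C2 and C3 of 15 (racemic, one enantiomer drawn) | COC(=O)c1c(C)cc2O[C@]3(c4c(C)cc(OCc5ccccc5)c(OCc5ccccc5)c4OCc4ccccc4)OO[C@@H]3c2c1O
F2 | step 10 | methyl 2-hydroxy-3,6-dimethyl-4-{[2,3,4-tris(benzyloxy)-6-methylbenzoyl]oxy}benzoate | COC(=O)c1c(C)cc(OC(=O)c2c(C)cc(OCc3ccccc3)c(OCc3ccccc3)c2OCc2ccccc2)c(C)c1O
F3 | step 5 | 2-iodo-5-methyl-1,3-phenylene diacetate | CC(=O)Oc1cc(C)cc(OC(C)=O)c1I
F4 | step 5 | 5-methyl-2-{[2,3,4-tris(benzyloxy)-6-methylphenyl]ethynyl}-1,3-phenylene diacetate | CC(=O)Oc1cc(C)cc(OC(C)=O)c1C#Cc1c(C)cc(OCc2ccccc2)c(OCc2ccccc2)c1OCc1ccccc1
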